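# Proposed total synthesis of CNP0558742.1 by dearomative palladium spirocyclization of a phenolic aryl benzoate

## The problem

CNP0558742.1 is a bis-diterpenoid. A 20-carboxy-labd-8(17)-ene-type trans-decalin is tied through the C11 methylene to C12 of a cyclohexane (C12, C13, C14, C15, C17′, C15′). That ring is spiro-fused at C15′ to the γ-lactone (carbonyl C16′, oxygen on C13′) of a 7′β-acetoxytotarane, whose aromatic carbon C14′ is the second spiro substituent.

Nine stereocentres must be set. C5, C10, C5′ and C10′ are terpenoid ring-fusion centres best taken from the chiral pool. C9 and C7′ lie next to them and can be set under their control. The quaternary C15′ has no neighbour that can direct it and needs a reagent. Once C15′ exists, its two unlike faces (aryl side C14′/C8′/C7′ against lactone carbonyl C16′) can direct C12, and an axial substituent on C12 can then direct C14.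

On the central ring the C11 arm and the C14 hydroxyl are both cis to C14′, so the bulky arm points into the crowded quadrant beside the 7′β-acetate. C12 therefore has to be set kinetically.

Several groups restrict the conditions:
- the phenolic lactone and the benzylic acetate exclude hydroxide;
- the two 1,1-disubstituted alkenes (C8=C17, C13=C16) exclude strong acid, hydrogenation and electrophilic oxidants late in the route;
- the neopentyl C20 acid cannot be freed by ester hydrolysis.

The feature that opens the synthesis is the substitution pattern of the cyclohexane. Oxygen sits on C14, para to the spiro carbon C15′. The one-carbon branch C16 sits on C13, ortho to that oxygen. C15′ carries the carboxyl carbon C16′. This is the pattern of a 4-hydroxy-3-(hydroxymethyl)benzoic acid, so the central ring can be brought in as a benzene ring and the quaternary centre made by arylating C15′ of its phenolate.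

## Retrosynthesis

**Protecting group on C20 (48 ⇒ 47).** The last cut is the O–alkyl bond of a 2-(trimethylsilyl)ethyl ester. Fluoride attacks silicon, far from the hindered carbonyl, so acid 48 is released from 47 without touching the acetate or the lactone. The forward step only has to be non-basic.

**C14–H, C12–H and the C15/C17′ hydrogens (47 ⇒ 46 ⇒ 43 ⇒ 42 ⇒ 41).** Alcohol 47 is cut at C14–H back to α-methylene ketone 46. Ketone 46 is cut at C12–H back to hydroxymethyl enone 43, through a reductive 1,3-transposition that moves the alkene from C12=C13 to C13=C16. Enone 43 comes from silyl ether 42, and 42 from dienone 41 by conjugate reduction of the unsubstituted arm C15=C17′. Reducing C14 before C12 was rejected: the only control would then be the spiro centre, four atoms away. In the chosen order C15′ directs C12 (adjacent) and the axial C11 arm directs C14 (1,3). The forward steps must deliver both hydrogens from the face of C16′.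

**C14′–C15′ (41 ⇒ 40), the key cut.** Breaking the aryl–quaternary carbon bond turns the dienone into phenol 40, an aryl 4-hydroxybenzoate with bromine on C14′. This removes the spiro centre, the lactone ring and the need to build a carbocycle at all. Cutting C15′–C16′ or a ring bond of the cyclohexane would leave a quaternary centre to be made on a saturated ring. The forward reaction must arylate the phenolate at its para (ipso) carbon, keep the aryl ester intact under base, and choose the face so that C12 lies on the β-face of the totarane.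

**C16′–O ester (40 ⇒ 39 ⇒ 38 ⇒ 20 + 36).** The aryl ester is cut to benzoic acid 20 and bromophenol diol 36. The 7′-acetate is put on after the union (38 → 39) and the phenolic silyl ether is taken off last (39 → 40). The forward acylation must pick the phenol of 36 over its hindered secondary alcohol, which a phenol/amine acylation does.

**C11–C12 (20 ⇒ 19 ⇒ 11 + 17).** The benzylic bond is cut to primary iodide 11 and bromo aldehyde 17. An sp3–sp2 Negishi coupling forms it without a benzylic oxygen that would have to be removed next to an exocyclic alkene. The aldehyde survives organozinc chemistry and is oxidised to acid 20 afterwards.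

**Decalin 11 from carnosic acid (11 ⇒ 10 ⇒ 9 ⇒ 5 ⇒ 3 ⇒ 2 ⇒ 1).** Carnosic acid 1 supplies C5, C10 and the C20 carboxyl. Its aromatic ring is cut twice by ozone, between the two oxygenated carbons and at C13=C14 (abietane numbering), leaving C8=C9 with two one-carbon stubs (enal ester 5). The aromatic CH becomes C17. A tosylhydrazone reduction with alkene migration turns the enal into the exocyclic methylene and sets 9α-H (9). This uses both stubs; routes through a C8 ketone would discard one carbon and add it back.

**Arene 17 (17 ⇒ 15 ⇒ 14 ⇒ 13 ⇒ 12).** 2-Bromo-6-hydroxybenzaldehyde 12 already carries bromine (C12), the C16 carbon at aldehyde level and the C14 oxygen. Only the C16′ carbon is missing; it is introduced para to the hydroxyl through iodination and iodine–magnesium exchange. A 2-methylphenol would need a benzylic oxidation in addition.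

**Totarane 36 from sclareol (36 ⇒ 34 ⇒ 32 ⇒ 30 ⇒ 28 ⇒ 27 ⇒ 25 ⇒ 24 ⇒ 21).** Sclareol 21 supplies C5′ and C10′. Ring C′ is closed by aldol condensation of dione 27. Bromine is placed on C14′ at the enone stage (28 → 30), where the α-carbon is the only reactive site, and not on the phenol, where C12′ would compete. Aromatisation, benzylic oxidation and axial hydride delivery give the 7′β-alcohol.

## Roads not taken

**Alternative 1: cationic bicyclization to the totarane lactone.** The cut is C4′–C5′ and C10′–C9′: rings A′ and B′ are opened to benzofuranone A2, which carries an (E)-homogeranyl chain with the acetate already on benzylic C7′. In the forward key step, SnCl4 with a phenol as proton source would protonate the terminal alkene, and the C5′=C10′ alkene and then aromatic C9′ would trap the cations to give A1.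
- Merits: two rings, two C–C bonds and the trans ring fusion in one step from an arene and a geranyl unit. No regioselective bromination is needed. The totarane half would be reached in far fewer steps than the nine from sclareol to 36; in step count it is the better road to that half.
- Weak points: A1 still has C15′ as a methylene, so the spiro centre, the whole cyclohexane, C12 and C14 remain unsolved. The arene is an acylated phenol and a weak terminator. The benzylic acetate sits next to a Lewis acid and a cationic chain. All absolute configuration rests on one acyclic acetate centre that must be made enantioselectively and must relay to C5′ and C10′.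
- Against its brevity the chosen plan sets enantiopure ring-fusion centres from sclareol and a key step that creates the quaternary spiro centre, which Alternative 1 leaves open.

**Alternative 2: late aryne Diels–Alder for rings B′ and A′.** The cut is C7′–C8′ and C9′–C10′. CsF would release the aryne from silyl triflate A4, a spiro benzofuranone that already carries the decalin and the cyclohexenone, and dienyl methyl ether A5 would add across it to give A3.
- Merits: it is the most convergent of the four plans. The spiro centre would be made on a benzofuranone without a peri substituent, which is less crowded than closing 40 next to C7′; in this respect it is better than the chosen plan.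
- Weak points: the aryne is unsymmetrical and two orientations of addition are possible. C10′ and C7′ form far from C15′, so no facial control is available. A3 then needs a trans-selective reduction of C5′=C6′ in the presence of two exocyclic alkenes and an enone, and the 7′α-methyl ether must become a 7′β-acetate by ether cleavage and inversion, all on the most sensitive compound.
- The chosen plan sets against the greater convergence four totarane stereocentres fixed before the union and only reductions after the key step.

**Alternative 3: Meinwald ring contraction.** The cut is C12–C15′. BF3·OEt2 would open the benzylic C15′–O bond of aryl cycloheptene oxide A7, C12 would migrate from C16′ to C15′, and the ring would contract to aldehyde A6; oxidation and lactonisation would follow.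
- Merits: C12 and C14 are in place before the quaternary centre forms, and C15′ is created stereospecifically by a 1,2-shift. No late, remotely controlled reduction is needed; here Alternative 3 is better than the chosen plan, which sets C12 and C14 after C15′. No metal-catalysed step has to work at a hindered aryl bromide.
- Weak points: A7 needs a stereodefined seven-membered ring with a di-ortho-substituted aryl on a trisubstituted epoxide, made face-selectively beside two exocyclic alkenes. Hydride shift to a ketone competes with migration of C12. The cationic conditions threaten the 1,1-disubstituted alkenes and the benzylic acetate. Two further oxidation-state changes are needed after A6.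
- The chosen plan answers with a central ring that comes from a benzene in four steps, and with three fragments that are joined by two robust couplings.

Key step: step 25

Assumption: C17 is the exocyclic methylene carbon on C8, C15 the ring CH2 next to C14, and C15′, C16′, C17′ the spiro carbon, the lactone carbonyl and the ring CH2 next to the spiro carbon; intermediate 4 stands for a mixture of peroxides and 22 for a mixture of C14 epimers.

## Route

Step 1
Reactants: 1 carnosic acid
Product: 2 2-(trimethylsilyl)ethyl carnosate
Conditions: Me3SiCH2CH2OC(=NH)CCl3, toluene, 100 °C, Ar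
Reagents that add atoms: 2-(trimethylsilyl)ethyl 2,2,2-trichloroacetimidate, C[Si](C)(C)CCOC(=N)C(Cl)(Cl)Cl
Why: Promoter-free imidate esterification: the carboxylic acid protonates the imidate and is alkylated, so the hindered C20 acid is esterified without activating its carbonyl and the catechol, too weakly acidic, is left alone.

Step 2
Reactants: 2 2-(trimethylsilyl)ethyl carnosate
Product: 3 2-(trimethylsilyl)ethyl 11,12-di-O-methylcarnosate
Conditions: MeI, K2CO3, DMF, 40 °C, Ar
Reagents that add atoms: iodomethane, CI
Why: Williamson etherification of both phenols; the dimethyl ether is stable to air and gives the ring the veratrole pattern that ozone cleaves between the oxygenated carbons.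

Step 3
Reactants: 3 2-(trimethylsilyl)ethyl 11,12-di-O-methylcarnosate
Product: 5 enal diester of the trans-decalin (C8=C9; CHO C17 on C8; CO2Me C11 on C9; 10β-CO2CH2CH2SiMe3), via methoxy hydroperoxide 4 (not isolated)
Conditions: O3 (2.2 equiv), CH2Cl2/MeOH 4:1, −78 °C; Me2S, −78 °C → rt
Reagents that add atoms: ozone, [O-][O+]=O
Why: Ozonolysis of an electron-rich arene: the bond between the two methoxy carbons is cleaved first (veratrole to muconate), then the trisubstituted C13=C14 bond of the diene. The remaining C8=C9 bond is tetrasubstituted and flanked by two carbonyl groups, so it should survive.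

Step 4
Reactants: 5 enal diester
Product: 9 methyl ester with exocyclic C8=C17 and 9α-H (9β-CO2Me; 10β-CO2CH2CH2SiMe3), via tosylhydrazone 6 (not isolated), via N-boryl tosylhydrazine 7 (not isolated), via allylic diazene 8 (not isolated)
Conditions: TsNHNH2, 4 Å MS, CHCl3, rt; catecholborane, 0 °C; NaOAc·3H2O, 60 °C
Reagents that add atoms: none
Why: Reduction of an α,β-unsaturated tosylhydrazone with alkene migration: hydroboration of C=N, loss of sulfinate and a retro-ene shift of the diazene hydrogen to C9 with loss of N2 give the exocyclic methylene. The hydrogen should arrive on the α-face, opposite the axial C10 ester, which is also the thermodynamic (equatorial ester) arrangement.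

Step 5
Reactants: 9 methyl ester with exocyclic C8=C17
Product: 10 primary alcohol (C11–OH)
Conditions: iBu2AlH (2.5 equiv), CH2Cl2, −78 → −40 °C; aq. potassium sodium tartrate
Reagents that add atoms: none
Why: Hydride reduction of an ester: the C11 methyl ester on a secondary carbon is reduced while the angular neopentyl C20 ester is too hindered to react at low temperature.

Step 6
Reactants: 10 primary alcohol
Product: 11 primary iodide (C11–I)
Conditions: I2, PPh3, imidazole, CH2Cl2, 0 °C → rt
Reagents that add atoms: iodine, II
Why: Appel iodination under neutral conditions, which leaves the exocyclic alkene and the silylethyl ester untouched.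

Step 7
Reactants: 12 2-bromo-6-hydroxybenzaldehyde
Product: 13 2-bromo-6-hydroxy-3-iodobenzaldehyde
Conditions: NIS, TsOH·H2O (10 mol%), MeCN, 0 °C → rt
Reagents that add atoms: N-iodosuccinimide, O=C1CCC(=O)N1I
Why: Electrophilic aromatic iodination, expected para to the hydroxyl as in the 5-halogenation of salicylaldehydes; this marks the future C15′.

Step 8
Reactants: 13 2-bromo-6-hydroxy-3-iodobenzaldehyde
Product: 14 3-bromo-2-(hydroxymethyl)-4-iodophenol
Conditions: NaBH4, MeOH, 0 °C
Reagents that add atoms: none
Why: Borohydride reduction of the aldehyde to the C16 alcohol.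

Step 9
Reactants: 14 3-bromo-2-(hydroxymethyl)-4-iodophenol
Product: 15 bis(tert-butyldimethylsilyl) ether of 14
Conditions: TBSCl (2.4 equiv), imidazole, DMF, rt
Reagents that add atoms: tert-butyldimethylsilyl chloride, CC(C)(C)[Si](C)(C)Cl
Why: Silylation of both hydroxyls in one operation; the aryl and the alkyl silyl ether can later be told apart because only the aryl ether is cleaved by bifluoride.

Step 10
Reactants: 15 bis(tert-butyldimethylsilyl) ether of 14
Product: 17 2-bromo-4-(tert-butyldimethylsilyloxy)-3-[(tert-butyldimethylsilyloxy)methyl]benzaldehyde, via arylmagnesium chloride 16 (not isolated)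
Conditions: iPrMgCl·LiCl, THF, −20 °C; DMF, −20 °C → rt; aq. NH4Cl
Reagents that add atoms: N,N-dimethylformamide, CN(C)C=O
Why: Iodine–magnesium exchange is much faster at C–I than at C–Br, and the ortho-bromo Grignard reagent is stable at −20 °C; formylation with DMF installs C16′.

Step 11
Reactants: 11 primary iodide; 17 2-bromo-4-(tert-butyldimethylsilyloxy)-3-[(tert-butyldimethylsilyloxy)methyl]benzaldehyde
Product: 19 benzaldehyde carrying the decalin CH2 (C11) on C12, via alkylzinc iodide 18 (not isolated)
Conditions: Zn dust, LiCl, THF, 40 °C; then 17, Pd(OAc)2 (3 mol%), SPhos (6 mol%), THF, 25 → 50 °C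
Reagents that add atoms: none
Why: Negishi sp3–sp2 coupling: the ortho-formyl group speeds oxidative addition into the flanked C–Br bond, and the bulky biaryl phosphine (2-dicyclohexylphosphino-2′,6′-dimethoxybiphenyl) favours reductive elimination over β-hydride elimination. Aldehyde and esters are inert to the alkylzinc halide.

Step 12
Reactants: 19 benzaldehyde carrying the decalin CH2 on C12
Product: 20 benzoic acid (C16′ carboxyl)
Conditions: NaClO2, NaH2PO4, 2-methyl-2-butene, t-BuOH/THF/H2O, 0 °C → rt
Reagents that add atoms: sodium chlorite, [Na+].[O-]Cl=O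
Why: Pinnick oxidation; the scavenger alkene takes up hypochlorous acid, so the exocyclic alkene and both silyl ethers survive.

Step 13
Reactants: 21 (−)-sclareol
Product: 24 8α-hydroxy-14,15-dinorlabdan-13-one, via 14,15-diol 22 (not isolated), via α-hydroxy aldehyde 23 (not isolated)
Conditions: OsO4 (2 mol%), NaIO4 (4 equiv), 2,6-lutidine, dioxane/H2O 3:1, rt
Reagents that add atoms: none
Why: Lemieux–Johnson oxidation: dihydroxylation and glycol cleavage of the vinyl group give an α-hydroxy aldehyde, which periodate cleaves once more to the methyl ketone.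

Step 14
Reactants: 24 8α-hydroxy-14,15-dinorlabdan-13-one
Product: 25 14,15-dinorlabd-8(17)-en-13-one
Conditions: SOCl2, pyridine, CH2Cl2, −78 °C
Reagents that add atoms: none
Why: E2 dehydration through the chlorosulfite: the leaving group is equatorial, so only a hydrogen of the axial C17 methyl can be antiperiplanar and the exocyclic alkene should form.

Step 15
Reactants: 25 14,15-dinorlabd-8(17)-en-13-one
Product: 27 14,15,17-trinorlabdane-8,13-dione, via methoxy hydroperoxide 26 (not isolated)
Conditions: O3, CH2Cl2/MeOH, −78 °C; Me2S, −78 °C → rt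
Reagents that add atoms: ozone, [O-][O+]=O
Why: Ozonolysis of the 1,1-disubstituted alkene removes C17 and leaves the C8 ketone.

Step 16
Reactants: 27 14,15,17-trinorlabdane-8,13-dione
Product: 28 podocarp-8(14)-en-13-one
Conditions: NaOMe, MeOH, reflux
Reagents that add atoms: none
Why: Intramolecular aldol condensation of the methyl ketone onto the C8 ketone closes ring C′; C9′ keeps the equatorial side chain (9α-H).

Step 17
Reactants: 28 podocarp-8(14)-en-13-one
Product: 30 14-bromopodocarp-8(14)-en-13-one, via 8,14-dibromide 29 (not isolated)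
Conditions: Br2, CH2Cl2, 0 °C; Et3N, 0 °C → rt
Reagents that add atoms: bromine, BrBr
Why: α-Bromination of an enone by addition and dehydrobromination; only C14′ can end up brominated, which settles the regiochemistry that a phenol bromination would leave open.

Step 18
Reactants: 30 14-bromopodocarp-8(14)-en-13-one
Product: 32 14-bromopodocarpa-8,11,13-trien-13-ol, via cross-conjugated dienone 31 (not isolated)
Conditions: DDQ, TsOH·H2O (cat.), 1,4-dioxane, 100 °C
Reagents that add atoms: none
Why: Quinone dehydrogenation of a cyclohexenone at the α′,β′-positions; the dienone has a hydrogen on C9′ and tautomerises to the phenol.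

Step 19
Reactants: 32 14-bromopodocarpa-8,11,13-trien-13-ol
Product: 33 13-acetate of 32
Conditions: Ac2O, pyridine, DMAP (cat.), CH2Cl2, rt
Reagents that add atoms: acetic anhydride, CC(=O)OC(C)=O
Why: Acylation of the phenol, which protects the ring against the chromium oxidant of the next step.

Step 20
Reactants: 33 13-acetate of 32
Product: 34 7-oxo 13-acetate
Conditions: CrO3, AcOH/H2O, rt
Reagents that add atoms: chromium trioxide, O=[Cr](=O)=O
Why: Benzylic oxidation; C7′ is the only benzylic CH2, since C10′ is quaternary.

Step 21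
Reactants: 34 7-oxo 13-acetate
Product: 36 14-bromopodocarpa-8,11,13-triene-7β,13-diol, via 7β-hydroxy 13-acetate 35 (not isolated)
Conditions: NaBH4, MeOH/THF, 0 °C; then K2CO3, MeOH, rt
Reagents that add atoms: none
Why: Borohydride reduction of the aryl ketone; hydride should add axially from the α-face (anti to the axial 6β-hydrogen) to give the pseudo-equatorial 7β-alcohol. Methanolysis then frees the phenol.

Step 22
Reactants: 20 benzoic acid; 36 14-bromopodocarpa-8,11,13-triene-7β,13-diol
Product: 38 aryl benzoate with free 7′β-hydroxyl, via acid chloride 37 (not isolated)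
Conditions: 20, 1-chloro-N,N,2-trimethylprop-1-en-1-amine, CH2Cl2, 0 °C → rt; then 36, Et3N, CH2Cl2, 0 °C → rt
Reagents that add atoms: none
Why: Neutral acid chloride formation followed by acylation of a phenol with a tertiary amine; the acidic ortho-bromophenol reacts while the hindered secondary benzylic alcohol, without an acyl-transfer catalyst, should not.

Step 23
Reactants: 38 aryl benzoate with free 7′β-hydroxyl
Product: 39 aryl benzoate 7′β-acetate
Conditions: Ac2O, pyridine, DMAP (cat.), rt
Reagents that add atoms: acetic anhydride, CC(=O)OC(C)=O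
Why: DMAP-catalysed acetylation of the only free hydroxyl.

Step 24
Reactants: 39 aryl benzoate 7′β-acetate
Product: 40 free phenol (C14–OH) with C16 silyl ether and C14′ bromide
Conditions: KHF2, MeOH/THF 2:1, rt
Reagents that add atoms: none
Why: Bifluoride cleaves aryl silyl ethers selectively (the phenolate is the better leaving group); the alkyl silyl ether, both esters and the silylethyl ester should be untouched under these weakly acidic conditions.

Step 25
Reactants: 40 free phenol with C14′ bromide
Product: 41 spiro cyclohexadienone lactone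
Conditions: Pd2(dba)3 (5 mol%), 2-(dicyclohexylphosphino)-2′-(dimethylamino)-1,1′-binaphthyl (12 mol%, enantiomer as required for the C15′ configuration of 41), K2CO3 (2 equiv), toluene (0.01 M), 90 °C
Reagents that add atoms: none
Why: Proposed new method: zerovalent palladium should insert into the C14′–Br bond; K2CO3 gives the phenolate, whose quinonoid resonance form is an ester enolate with its α-carbon at C15′, and this carbon binds divalent palladium to give a six-membered oxa-palladacycle from which C–C reductive elimination forms C14′–C15′. The closest known reaction types are the palladium-catalysed dearomative ipso-arylation of para-tethered phenols to spirocyclohexadienones (amine and carbon tethers) and the intramolecular α-arylation of anilide enolates to oxindoles. The five-membered lactone ring is closed by this reductive elimination as a spiro (ipso) closure, and the lost aromaticity is paid for by the new C–C bond and the dienone carbonyl. C15′ is set by the chiral biaryl phosphine on palladium, which decides whether the C12 or the C17′ edge of the phenolate lies on the β-face of the totarane; the 7′β-acetate beside C14′ is a secondary and possibly opposing bias, so both ligand enantiomers are to be compared. C- over O-arylation and ipso over ortho attack are fixed by the two-atom tether, which can reach only C15′. Survival of the aryl ester is helped by the low nucleophilicity of a 4-acylphenolate, by ortho substituents on both sides of the ester, by anhydrous carbonate in toluene and by high dilution. In the enolate form the O-aryl group can reach the geometry of a lactone more easily than in a neutral ester. The silyl ether on C16 keeps the ortho-hydroxybenzyl position from forming a quinone methide.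

Step 26
Reactants: 41 spiro cyclohexadienone lactone
Product: 42 spiro cyclohexenone (C12=C13–C14=O; C15 and C17′ saturated)
Conditions: [(Ph3P)CuH]6 (0.5 equiv), H2O (3 equiv), benzene/THF, rt
Reagents that add atoms: none
Why: Copper hydride conjugate reduction: only the β-unsubstituted enone arm C15=C17′ accepts hydride; the arm with fully substituted C12, the isolated alkene and the esters should not react.

Step 27
Reactants: 42 spiro cyclohexenone
Product: 43 2-(hydroxymethyl) enone (C16–OH)
Conditions: HF·pyridine, pyridine, THF, 0 °C → rt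
Reagents that add atoms: none
Why: Buffered fluoride cleavage of the primary silyl ether; the silylethyl ester needs free fluoride ion and should survive.

Step 28
Reactants: 43 2-(hydroxymethyl) enone
Product: 46 α-methylene ketone with C12–H (C13=C16; C14=O), via N-allyl sulfonylhydrazine 44 (not isolated), via allylic diazene 45 (not isolated)
Conditions: 2-nitrobenzenesulfonylhydrazide, PPh3, DEAD, THF, −30 °C; then rt
Reagents that add atoms: none
Why: Mitsunobu displacement at the primary allylic C16, loss of sulfinic acid, and retro-ene loss of N2 from the monoalkyl diazene (reductive 1,3-transposition) move the alkene to C13=C16 and put hydrogen on C12. The hydrogen should arrive on the face of the lactone carbonyl C16′, because the other face of C12 is covered by C8′, C7′ and the 7′β-acetate, so the C11 arm ends cis to C14′.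

Step 29
Reactants: 46 α-methylene ketone
Product: 47 2-(trimethylsilyl)ethyl ester of the target (14-OH cis to the C11 arm)
Conditions: NaBH4, CeCl3·7H2O, MeOH/THF, −78 °C
Reagents that add atoms: none
Why: Luche 1,2-reduction: the C11 arm should be axial (allylic strain with the exocyclic methylene) and block the face of C14 that it shares with C14′, so hydride should enter from the C16′ face and give the alcohol cis to the arm.

Step 30
Reactants: 47 2-(trimethylsilyl)ethyl ester of the target
Product: 48 CNP0558742.1
Conditions: (Me2N)3S+ Me3SiF2−, DMF, 0 °C → rt; aq. NH4Cl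
Reagents that add atoms: none
Why: Fluoride-induced β-elimination of the 2-silylethyl ester (ethene and fluorosilane are lost); attack is at silicon, so the hindered C20 carboxylate is freed without base strong enough to open the lactone or the acetate.

## Compound list

1 | carnosic acid | CC(C)c1cc2CC[C@H]3C(C)(C)CCC[C@]3(C(=O)O)c2c(O)c1O | starting material
2 | 2-(trimethylsilyl)ethyl carnosate | CC(C)c1cc2CC[C@H]3C(C)(C)CCC[C@]3(C(=O)OCC[Si](C)(C)C)c2c(O)c1O | intermediate
3 | 2-(trimethylsilyl)ethyl 11,12-di-O-methylcarnosate | CC(C)c1cc2CC[C@H]3C(C)(C)CCC[C@]3(C(=O)OCC[Si](C)(C)C)c2c(OC)c1OC | intermediate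
4 | methoxy hydroperoxide at C17 (CH(OMe)OOH on C8; representative peroxide) | COC(=O)C1=C(C(OC)OO)CC[C@H]2C(C)(C)CCC[C@]12C(=O)OCC[Si](C)(C)C | intermediate
5 | enal diester: 5α-H trans-decalin, C8=C9, CHO (C17) on C8, CO2Me (C11) on C9, 10β-CO2CH2CH2SiMe3 | COC(=O)C1=C(C=O)CC[C@H]2C(C)(C)CCC[C@]12C(=O)OCC[Si](C)(C)C | intermediate
6 | tosylhydrazone of 5 | COC(=O)C1=C(/C=N/NS(=O)(=O)c3ccc(C)cc3)CC[C@H]2C(C)(C)CCC[C@]12C(=O)OCC[Si](C)(C)C | intermediate
7 | N-(1,3,2-benzodioxaborol-2-yl) N′-tosylhydrazine on C17 | COC(=O)C1=C(CN(B3Oc4ccccc4O3)NS(=O)(=O)c3ccc(C)cc3)CC[C@H]2C(C)(C)CCC[C@]12C(=O)OCC[Si](C)(C)C | intermediate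
8 | allylic diazene (C17H2–N=NH on C8) | COC(=O)C1=C(CN=N)CC[C@H]2C(C)(C)CCC[C@]12C(=O)OCC[Si](C)(C)C | intermediate
9 | methyl ester: exocyclic C8=C17, 9α-H, 9β-CO2Me, 10β-CO2CH2CH2SiMe3 | C=C1CC[C@H]2C(C)(C)CCC[C@]2(C(=O)OCC[Si](C)(C)C)[C@H]1C(=O)OC | intermediate
10 | primary alcohol (C11–OH on C9, otherwise as 9) | C=C1CC[C@H]2C(C)(C)CCC[C@]2(C(=O)OCC[Si](C)(C)C)[C@H]1CO | intermediate
11 | primary iodide (C11–I) | C=C1CC[C@H]2C(C)(C)CCC[C@]2(C(=O)OCC[Si](C)(C)C)[C@H]1CI | intermediate
12 | 2-bromo-6-hydroxybenzaldehyde | O=Cc1c(O)cccc1Br | starting material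
13 | 2-bromo-6-hydroxy-3-iodobenzaldehyde | O=Cc1c(O)ccc(I)c1Br | intermediate
14 | 3-bromo-2-(hydroxymethyl)-4-iodophenol | OCc1c(O)ccc(I)c1Br | intermediate
15 | bis(tert-butyldimethylsilyl) ether of 14 | CC(C)(C)[Si](C)(C)OCc1c(O[Si](C)(C)C(C)(C)C)ccc(I)c1Br | intermediate
16 | arylmagnesium chloride from 15 (Mg in place of I) | CC(C)(C)[Si](C)(C)OCc1c(O[Si](C)(C)C(C)(C)C)ccc([Mg]Cl)c1Br | intermediate
17 | 2-bromo-4-(tert-butyldimethylsilyloxy)-3-[(tert-butyldimethylsilyloxy)methyl]benzaldehyde | CC(C)(C)[Si](C)(C)OCc1c(O[Si](C)(C)C(C)(C)C)ccc(C=O)c1Br | intermediate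
18 | alkylzinc iodide from 11 | C=C1CC[C@H]2C(C)(C)CCC[C@]2(C(=O)OCC[Si](C)(C)C)[C@H]1C[Zn]I | intermediate
19 | benzaldehyde with decalin CH2 (C11) on C12, CH2OTBS on C13, OTBS on C14 | C=C1CC[C@H]2C(C)(C)CCC[C@]2(C(=O)OCC[Si](C)(C)C)[C@H]1Cc1c(CO[Si](C)(C)C(C)(C)C)c(O[Si](C)(C)C(C)(C)C)ccc1C=O | intermediate
20 | benzoic acid corresponding to 19 | C=C1CC[C@H]2C(C)(C)CCC[C@]2(C(=O)OCC[Si](C)(C)C)[C@H]1Cc1c(CO[Si](C)(C)C(C)(C)C)c(O[Si](C)(C)C(C)(C)C)ccc1C(=O)O | intermediate
21 | (−)-sclareol | C[C@]12CCCC([C@@H]1CC[C@@]([C@@H]2CC[C@](C)(C=C)O)(C)O)(C)C | starting material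
22 | sclareol 14,15-diol (tetraol, C14 epimers) | C[C@]12CCCC([C@@H]1CC[C@@]([C@@H]2CC[C@](C)(C(O)CO)O)(C)O)(C)C | intermediate
23 | 8α,13-dihydroxy-15-norlabdan-14-al | C[C@]12CCCC([C@@H]1CC[C@@]([C@@H]2CC[C@](C)(C=O)O)(C)O)(C)C | intermediate
24 | 8α-hydroxy-14,15-dinorlabdan-13-one | C[C@]12CCCC([C@@H]1CC[C@@]([C@@H]2CCC(C)=O)(C)O)(C)C | intermediate
25 | 14,15-dinorlabd-8(17)-en-13-one | C[C@]12CCCC([C@@H]1CCC(=C)[C@@H]2CCC(C)=O)(C)C | intermediate
26 | 8-hydroperoxy-8-methoxy-14,15,17-trinorlabdan-13-one (C8 epimers) | C[C@]12CCCC([C@@H]1CCC(OC)(OO)[C@@H]2CCC(C)=O)(C)C | intermediate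
27 | 14,15,17-trinorlabdane-8,13-dione | C[C@]12CCCC([C@@H]1CCC(=O)[C@@H]2CCC(C)=O)(C)C | intermediate
28 | podocarp-8(14)-en-13-one | C[C@]12CCCC(C)(C)[C@@H]1CCC3=CC(=O)CC[C@H]23 | intermediate
29 | 8,14-dibromopodocarpan-13-one (trans-dibromide) | C[C@]12CCCC(C)(C)[C@@H]1CCC3(Br)C(Br)C(=O)CC[C@H]23 | intermediate
30 | 14-bromopodocarp-8(14)-en-13-one | C[C@]12CCCC(C)(C)[C@@H]1CCC3=C(Br)C(=O)CC[C@H]23 | intermediate
31 | 14-bromopodocarpa-8(14),11-dien-13-one | C[C@]12CCCC(C)(C)[C@@H]1CCC3=C(Br)C(=O)C=C[C@H]23 | intermediate
32 | 14-bromopodocarpa-8,11,13-trien-13-ol | C[C@]12CCCC(C)(C)[C@@H]1CCc3c(Br)c(O)ccc32 | intermediate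
33 | 14-bromopodocarpa-8,11,13-trien-13-yl acetate | C[C@]12CCCC(C)(C)[C@@H]1CCc3c(Br)c(OC(C)=O)ccc32 | intermediate
34 | 14-bromo-7-oxopodocarpa-8,11,13-trien-13-yl acetate | C[C@]12CCCC(C)(C)[C@@H]1CC(=O)c3c(Br)c(OC(C)=O)ccc32 | intermediate
35 | 14-bromo-7β-hydroxypodocarpa-8,11,13-trien-13-yl acetate | C[C@]12CCCC(C)(C)[C@@H]1C[C@H](O)c3c(Br)c(OC(C)=O)ccc32 | intermediate
36 | 14-bromopodocarpa-8,11,13-triene-7β,13-diol | C[C@]12CCCC(C)(C)[C@@H]1C[C@H](O)c3c(Br)c(O)ccc32 | intermediate
37 | acid chloride of 20 | C=C1CC[C@H]2C(C)(C)CCC[C@]2(C(=O)OCC[Si](C)(C)C)[C@H]1Cc1c(CO[Si](C)(C)C(C)(C)C)c(O[Si](C)(C)C(C)(C)C)ccc1C(=O)Cl | intermediate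
38 | 14′-bromoaryl benzoate with 7′β-OH, C14–OTBS and C16–OTBS | C=C1CC[C@H]2C(C)(C)CCC[C@]2(C(=O)OCC[Si](C)(C)C)[C@H]1Cc1c(CO[Si](C)(C)C(C)(C)C)c(O[Si](C)(C)C(C)(C)C)ccc1C(=O)Oc1ccc2c(c1Br)[C@@H](O)C[C@H]1C(C)(C)CCC[C@]21C | intermediate
39 | 7′β-acetate of 38 | C=C1CC[C@H]2C(C)(C)CCC[C@]2(C(=O)OCC[Si](C)(C)C)[C@H]1Cc1c(CO[Si](C)(C)C(C)(C)C)c(O[Si](C)(C)C(C)(C)C)ccc1C(=O)Oc1ccc2c(c1Br)[C@@H](OC(C)=O)C[C@H]1C(C)(C)CCC[C@]21C | intermediate
40 | key precursor: 14′-bromoaryl 4-hydroxybenzoate (free C14–OH, C16–OTBS, 7′β-OAc) | C=C1CC[C@H]2C(C)(C)CCC[C@]2(C(=O)OCC[Si](C)(C)C)[C@H]1Cc1c(CO[Si](C)(C)C(C)(C)C)c(O)ccc1C(=O)Oc1ccc2c(c1Br)[C@@H](OC(C)=O)C[C@H]1C(C)(C)CCC[C@]21C | intermediate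
41 | spiro cyclohexadienone lactone (C12=C13, C14=O, C15=C17′; C12 on the β-face of the totarane) | C=C1CC[C@H]2C(C)(C)CCC[C@]2(C(=O)OCC[Si](C)(C)C)[C@H]1CC1=C(CO[Si](C)(C)C(C)(C)C)C(=O)C=C[C@]12C(=O)Oc1ccc3c(c12)[C@@H](OC(C)=O)C[C@H]1C(C)(C)CCC[C@]31C | intermediate
42 | spiro cyclohexenone (C12=C13–C14=O, C16–OTBS) | C=C1CC[C@H]2C(C)(C)CCC[C@]2(C(=O)OCC[Si](C)(C)C)[C@H]1CC1=C(CO[Si](C)(C)C(C)(C)C)C(=O)CC[C@]12C(=O)Oc1ccc3c(c12)[C@@H](OC(C)=O)C[C@H]1C(C)(C)CCC[C@]31C | intermediate
43 | spiro 2-(hydroxymethyl) enone (C16–OH) | C=C1CC[C@H]2C(C)(C)CCC[C@]2(C(=O)OCC[Si](C)(C)C)[C@H]1CC1=C(CO)C(=O)CC[C@]12C(=O)Oc1ccc3c(c12)[C@@H](OC(C)=O)C[C@H]1C(C)(C)CCC[C@]31C | intermediate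
44 | N-allyl N-(2-nitrobenzenesulfonyl)hydrazine at C16 | C=C1CC[C@H]2C(C)(C)CCC[C@]2(C(=O)OCC[Si](C)(C)C)[C@H]1CC1=C(CN(N)S(=O)(=O)c4ccccc4[N+](=O)[O-])C(=O)CC[C@]12C(=O)Oc1ccc3c(c12)[C@@H](OC(C)=O)C[C@H]1C(C)(C)CCC[C@]31C | intermediate
45 | allylic diazene at C16 | C=C1CC[C@H]2C(C)(C)CCC[C@]2(C(=O)OCC[Si](C)(C)C)[C@H]1CC1=C(CN=N)C(=O)CC[C@]12C(=O)Oc1ccc3c(c12)[C@@H](OC(C)=O)C[C@H]1C(C)(C)CCC[C@]31C | intermediate
46 | α-methylene ketone (C12–H, C13=C16, C14=O; C11 arm cis to C14′) | C=C1CC[C@H]2C(C)(C)CCC[C@]2(C(=O)OCC[Si](C)(C)C)[C@H]1C[C@H]1C(=C)C(=O)CC[C@]12C(=O)Oc1ccc3c(c12)[C@@H](OC(C)=O)C[C@H]1C(C)(C)CCC[C@]31C | intermediate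
47 | 2-(trimethylsilyl)ethyl ester of CNP0558742.1 | C=C1CC[C@H]2C(C)(C)CCC[C@]2(C(=O)OCC[Si](C)(C)C)[C@H]1C[C@H]1C(=C)[C@@H](O)CC[C@]12C(=O)Oc1ccc3c(c12)[C@@H](OC(C)=O)C[C@H]1C(C)(C)CCC[C@]31C | intermediate
48 | CNP0558742.1 | C=C1CC[C@H]2C(C)(C)CCC[C@]2(C(=O)O)[C@H]1C[C@H]1C(=C)[C@@H](O)CC[C@]12C(=O)Oc1ccc3c(c12)[C@@H](OC(C)=O)C[C@H]1C(C)(C)CCC[C@]31C | target

## Step count and least certain steps

Total: 30 steps. Longest linear sequence: 18 steps (21 → 48, steps 13–21 and 22–30).

**Step 25 (key step, proposed new method).**
- What may go wrong: cleavage or transesterification of the aryl ester by carbonate or by the phenolate before cyclization; a slow ring closure because the ester must turn into the lactone-like geometry; and poor facial selectivity at C15′, since the 7′β-acetate may oppose the ligand.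

**Step 3.**
- What may go wrong: over-oxidation (cleavage of C8=C9) or unselective attack of ozone on the muconate diene.
- Fallback (sets out from 2, returns at 5): the two cleavages are done in separate known operations. Peracetic acid in acetic acid opens the catechol of 2 to the cis,cis-muconic diacid F1. TMSCHN2 in MeOH/toluene gives dimethyl ester F2. A Lemieux–Johnson oxidation (OsO4 cat., NaIO4) cleaves only the trisubstituted C13=C14 alkene to give 5.

**Step 4.**
- What may go wrong: acylation of the reduced hydrazine nitrogen by the neighbouring C11 ester (lactam formation) in competition with diazene formation, or incomplete face selectivity of hydrogen transfer to C9.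
- Fallback (sets out from 5, returns at 10): the ester is removed from the scene before the transposition. NaBH4/CeCl3·7H2O reduces the aldehyde and the hydroxy ester closes to butenolide F3. iBu2AlH (−78 → 0 °C) reduces F3 to allylic diol F4. A Mitsunobu reaction with 2-nitrobenzenesulfonylhydrazide at the less hindered C17 hydroxyl, followed by warming, gives 10 by the same diazene retro-ene shift.

**Step 11.**
- What may go wrong: slow transmetalation or reductive elimination at the doubly ortho-substituted aryl bromide, with protodezincation of 18 or β-hydride elimination taking over.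
- Fallback (sets out from 17 and 11, returns at 19): the polarity is reversed. Aldehyde 17 is protected as dimethyl acetal F5 (HC(OMe)3, TsOH). Bromine–lithium exchange (t-BuLi, −78 °C) and MgBr2 give the aryl Grignard reagent, which is alkylated with iodide 11 under Li2CuCl4 catalysis to F6. PPTS in wet acetone frees aldehyde 19.

**Step 28.**
- What may go wrong: poor facial selectivity of hydrogen transfer to C12 (both faces next to the spiro centre are hindered), or sluggish Mitsunobu displacement on the 2-(hydroxymethyl) enone.
- Fallback (sets out from 42, returns at 47): the hydrogen is delivered from palladium instead. NaBH4/CeCl3·7H2O reduces 42 to allylic alcohol F7. HF·pyridine gives diol F8. ClCO2Me/pyridine at −20 °C converts the primary hydroxyl into methyl carbonate F9. Pd(OAc)2/PBu3/HCO2NH4 (formate reduction of the allylic carbonate, hydride to the more substituted terminus C12) gives 47. In this order C14 is set under the remote control of the spiro centre only.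

**Step 29.**
- What may go wrong: conjugate reduction of the exocyclic enone, or hydride attack from the wrong face if the C11 arm is not axial, giving the C14 epimer.
- Fallback (sets out from 46, returns at 47): the epimeric alcohol F10 is inverted. A Mitsunobu reaction with chloroacetic acid gives chloroacetate F11 with the required configuration; thiourea and NaHCO3 in ethanol remove the chloroacetyl group without touching the acetate or the lactone and give 47.

## Further compounds

F1 | step 3 | cis,cis-muconic diacid from ring cleavage of 2 | OC(=O)C1=C(/C=C(/C(C)C)C(O)=O)CC[C@H]2C(C)(C)CCC[C@]12C(=O)OCC[Si](C)(C)C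
F2 | step 3 | dimethyl ester of F1 | COC(=O)C1=C(/C=C(/C(C)C)C(=O)OC)CC[C@H]2C(C)(C)CCC[C@]12C(=O)OCC[Si](C)(C)C
F3 | step 4 | butenolide (C11 carbonyl on C9, O–C17H2 on C8, C8=C9) | O=C3OCC(CC[C@H]2C(C)(C)CCC[C@]12C(=O)OCC[Si](C)(C)C)=C13
F4 | step 4 | allylic diol (C17–OH on C8, C11–OH on C9, C8=C9) | OCC(CC[C@H]2C(C)(C)CCC[C@]12C(=O)OCC[Si](C)(C)C)=C1CO
F5 | step 11 | dimethyl acetal of 17 | COC(OC)c1ccc(O[Si](C)(C)C(C)(C)C)c(CO[Si](C)(C)C(C)(C)C)c1Br
F6 | step 11 | dimethyl acetal of 19 | C=C1CC[C@H]2C(C)(C)CCC[C@]2(C(=O)OCC[Si](C)(C)C)[C@H]1Cc1c(CO[Si](C)(C)C(C)(C)C)c(O[Si](C)(C)C(C)(C)C)ccc1C(OC)OC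
F7 | step 28 | allylic alcohol from 42 (C12=C13, C14–OH, C16–OTBS) | C=C1CC[C@H]2C(C)(C)CCC[C@]2(C(=O)OCC[Si](C)(C)C)[C@H]1CC1=C(CO[Si](C)(C)C(C)(C)C)[C@@H](O)CC[C@]12C(=O)Oc1ccc3c(c12)[C@@H](OC(C)=O)C[C@H]1C(C)(C)CCC[C@]31C
F8 | step 28 | C14,C16 diol from F7 | C=C1CC[C@H]2C(C)(C)CCC[C@]2(C(=O)OCC[Si](C)(C)C)[C@H]1CC1=C(CO)[C@@H](O)CC[C@]12C(=O)Oc1ccc3c(c12)[C@@H](OC(C)=O)C[C@H]1C(C)(C)CCC[C@]31C
F9 | step 28 | C16 methyl carbonate of F8 | C=C1CC[C@H]2C(C)(C)CCC[C@]2(C(=O)OCC[Si](C)(C)C)[C@H]1CC1=C(COC(=O)OC)[C@@H](O)CC[C@]12C(=O)Oc1ccc3c(c12)[C@@H](OC(C)=O)C[C@H]1C(C)(C)CCC[C@]31C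
F10 | step 29 | C14 epimer of 47 | C=C1CC[C@H]2C(C)(C)CCC[C@]2(C(=O)OCC[Si](C)(C)C)[C@H]1C[C@H]1C(=C)[C@H](O)CC[C@]12C(=O)Oc1ccc3c(c12)[C@@H](OC(C)=O)C[C@H]1C(C)(C)CCC[C@]31C
F11 | step 29 | C14 chloroacetate of 47 | C=C1CC[C@H]2C(C)(C)CCC[C@]2(C(=O)OCC[Si](C)(C)C)[C@H]1C[C@H]1C(=C)[C@@H](OC(=O)CCl)CC[C@]12C(=O)Oc1ccc3c(c12)[C@@H](OC(C)=O)C[C@H]1C(C)(C)CCC[C@]31C
A1 | alternative 1 | totarane-fused benzofuranone with C15′H2 and 7β-acetate | C1C(=O)Oc2ccc3c(c21)[C@@H](OC(C)=O)C[C@H]1C(C)(C)CCC[C@]31C
A2 | alternative 1 | 4-[(3E)-1-acetoxy-4,8-dimethylnona-3,7-dienyl]benzofuran-2(3H)-one | O=C1Cc2c(O1)cccc2[C@@H](OC(C)=O)C/C=C(\C)CCC=C(C)C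
A3 | alternative 2 | aryne cycloadduct with 10′β-methyl, C5′=C6′ alkene and 7′α-methoxy group | C=C1CC[C@H]2C(C)(C)CCC[C@]2(C(=O)OCC=C)[C@H]1CC1=CC(=O)CC[C@]12C(=O)Oc1ccc3c(c12)[C@H](OC)C=C1C(C)(C)CCC[C@]31C
A4 | alternative 2 | spiro benzofuranone silyl triflate (aryne precursor; SiMe3 on C8′, OTf on C9′) | C=C1CC[C@H]2C(C)(C)CCC[C@]2(C(=O)OCC=C)[C@H]1CC1=CC(=O)CC[C@]12C(=O)Oc1ccc(OS(=O)(=O)C(F)(F)F)c([Si](C)(C)C)c12
A5 | alternative 2 | 2-[(E)-2-methoxyvinyl]-1,3,3-trimethylcyclohexene | CO/C=C/C1=C(C)CCCC1(C)C
A6 | alternative 3 | 1-aryl cyclohexanecarbaldehyde with C16′ formyl on the spiro carbon | C=C1CC[C@H]2C(C)(C)CCC[C@]2(C(=O)OCC[Si](C)(C)C)[C@H]1C[C@H]1C(=C)[C@@H](O[Si](C)(C)C(C)(C)C)CC[C@@]1(C=O)c1c(O[Si](C)(C)C(C)(C)C)ccc2c1[C@@H](OC(C)=O)C[C@H]1C(C)(C)CCC[C@]21C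
A7 | alternative 3 | aryl cycloheptene oxide (epoxide across C15′–C16′, aryl on C15′) | C=C1CC[C@H]2C(C)(C)CCC[C@]2(C(=O)OCC[Si](C)(C)C)[C@H]1C[C@H]1C(=C)[C@@H](O[Si](C)(C)C(C)(C)C)CC[C@@]2(O[C@H]12)c1c(O[Si](C)(C)C(C)(C)C)ccc2c1[C@@H](OC(C)=O)C[C@H]1C(C)(C)CCC[C@]21C
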